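The dearomatised ring is numbered as a cyclohexa-2,5-dienone: C1 carbonyl, C2 (methyl), C3 and C5 (enol carbons), C4 (quaternary stereocentre), C6 (bridge). Its 1,3,5-oxygenation lets C5–C6–C1 be read as a malonyl unit and C2–C3–C4 as a ketone with both α-carbons. An Effenberger-type [3+3] annulation of malonyl dichloride with an acyclic 1-silyloxy-3-alkoxydiene, which already carries prenyl and the latent isobutyryl group on C4, forges C1–C2 and C4–C5 in one operation and sets C4. The C3 oxygen bears an acid-labile chiral 1-arylethyl group that excludes pyrone formation and steers ring closure. An ortho-quinone methide coupling then adds the aromatic half.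

Key step: step 4

Remark: 1-(2,4,6-triisopropylphenyl)ethanol (as a single enantiomer) and phlorisobutyrophenone are taken as purchasable, and enol tautomers are drawn as in the target.

Step 1
Reactants: 1 1-(2,4,6-triisopropylphenyl)ethanol as the single enantiomer that leads to 4R in step 4; 2 trichloroethylene; 3 prenyl bromide (1-bromo-3-methylbut-2-ene)
Product: 7 1-(2,4,6-triisopropylphenyl)ethyl 5-methylhex-4-en-1-ynyl ether, via dichlorovinyl ether 4 (not isolated), via chloroalkynyl ether 5 (not isolated), via lithium alkoxyacetylide 6 (not isolated)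
Conditions: KH, THF, 0 °C; 2, −50 °C to rt; n-BuLi (2.4 equiv), −78 to −40 °C; 3, HMPA, −78 °C to rt
Reagents that add atoms: trichloroethylene ClC=C(Cl)Cl; prenyl bromide CC(C)=CCBr
Why: This is the alkoxide/trichloroethylene route to ynol ethers: the potassium alkoxide substitutes 2, n-BuLi effects HCl elimination and then Cl–Li exchange, and the lithium alkoxyacetylide is alkylated (SN2) at the primary carbon of 3, none of which touches the benzylic stereocentre.

Step 2
Reactants: 7 ynol ether; 8 ethylmagnesium bromide; 9 isobutyryl chloride
Product: 11 (E)-2-methyl-4-(3-methylbut-2-enyl)-5-[1-(2,4,6-triisopropylphenyl)ethoxy]hept-4-en-3-one, via alkenylcopper 10 (not isolated)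
Conditions: 8, CuBr·SMe2, Et2O/Me2S, −45 °C; 7, −45 to −25 °C; then 9, Pd(PPh3)4 (5 mol %), THF, −25 to 0 °C
Reagents that add atoms: ethylmagnesium bromide CC[Mg]Br; isobutyryl chloride CC(C)C(=O)Cl
Why: syn-Carbocupration of an ynol ether puts ethyl on the oxygen-bearing, electrophilic alkyne carbon (future C3) and copper on the other (future C4), and Pd(0)-catalysed acylation of the alkenylcopper goes with retention, so the tetrasubstituted β-alkoxy enone should form as one regioisomer, which O-alkylation of the unsymmetrical 1,3-diketone could not guarantee.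

Step 3
Reactants: 11 β-alkoxy enone
Product: 13 2-methyl-4-(3-methylbut-2-enyl)-5-[1-(2,4,6-triisopropylphenyl)ethoxy]-3-(trimethylsilyloxy)hepta-3,5-diene, via lithium dienolate 12 (not isolated)
Conditions: LDA, THF, −78 °C; TMSCl, −78 to 0 °C; non-aqueous work-up (pentane, filtration)
Reagents that add atoms: chlorotrimethylsilane C[Si](C)(C)Cl
Why: Vinylogous (γ) deprotonation is favoured because the ethyl CH2 (future C2) lies cis to the carbonyl and the only α'-hydrogen is a hindered tertiary one, and O-silylation of the extended enolate gives a Chan/Brassard-type 1-silyloxy-3-alkoxydiene whose alkene geometries are of no consequence.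

Step 4
Reactants: 13 silyl dienol ether; 14 malonyl dichloride
Product: 17 (4R)-5-hydroxy-2-methyl-4-(3-methylbut-2-enyl)-4-(2-methylpropanoyl)-3-[1-(2,4,6-triisopropylphenyl)ethoxy]cyclohexa-2,5-dien-1-one, via β-keto acid chloride 15 (not isolated), via dienylketene 16 (not isolated)
Conditions: 14 (1.0 equiv), CH2Cl2, high dilution, slow addition of 13, −78 °C; then 2,6-di-tert-butyl-4-methylpyridine (1.1 equiv), −78 to 0 °C; chromatographic removal of the C4 epimer
Reagents that add atoms: malonyl dichloride O=C(Cl)CC(=O)Cl
Why: Proposed new method: the terminal diene carbon (future C2) attacks one acyl chloride of 14 with loss of TMSCl (C1–C2 bond), β-keto acid chloride 15 enolises towards C2 and gives up HCl to the hindered base, and dienylketene 16 closes between the ketene carbon and the fully substituted enol ether carbon (C4–C5 bond) to the dienone, drawn as its cross-conjugated tautomer. The closest known reaction types are the Effenberger cyclisation (α,α'-double C-acylation of alkyl enol ethers by malonyl dichloride), the terminal C-acylation of Chan- and Brassard-type dienes by acid chlorides and the ring closure of dienylketenes in Danheiser and Moore benzannulations; new are their merger on an acyclic push–pull diene and the auxiliary control. The single new ring, the six-membered carbocycle, closes by a thermal disrotatory 6π electrocyclisation of the ketene-terminated triene, formally an intramolecular C-acylation of C4. C4 is controlled by the 1-arylethyl group on the C3 oxygen: this oxygen is flanked by the C2 methyl and the C4 prenyl CH2 (isobutyryl trans to oxygen, as in 11), so its O–CH bond should stand perpendicular to the triene plane with the carbinol hydrogen over the π system and the triisopropylphenyl group over the less crowded C2 side, which covers one face of C4 and leaves the other open; the auxiliary enantiomer is chosen so that attack on the open face gives 4R. The step needs C- over O-acylation and 1:1 stoichiometry: the alkyl group on the C3 oxygen makes the 4-hydroxy-2-pyrone that free or silylated enols give impossible, the isobutyryl oxygen could only close an eight-membered ring, slow addition at high dilution disfavours 2:1 adducts and ketene dimers, and the base keeps HCl away from the prenyl group and the acid-labile auxiliary. Since the two C4 epimers are diastereomers, the minor one should be removable by chromatography at this stage.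

Step 5
Reactants: 17 auxiliary-bearing dienone
Product: 18 (4R)-3,5-dihydroxy-2-methyl-4-(3-methylbut-2-enyl)-4-(2-methylpropanoyl)cyclohexa-2,5-dien-1-one
Conditions: TFA (10 % v/v), CH2Cl2, 0 °C, short contact
Reagents that add atoms: none
Why: This is an SN1/E1 cleavage of a secondary benzylic vinylogous ester: the vinylogous carboxylate is a good leaving group, the hindered benzylic cation collapses to the unreactive styrene, and the short cold contact should spare the prenyl group and leave C4 untouched.

Step 6
Reactants: 19 phlorisobutyrophenone (2-methyl-1-(2,4,6-trihydroxyphenyl)propan-1-one); 3 prenyl bromide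
Product: 20 2-methyl-1-[2,4,6-trihydroxy-3-(3-methylbut-2-enyl)phenyl]propan-1-one
Conditions: 3 (1.0 equiv), KOH, H2O, 0 °C to rt
Reagents that add atoms: prenyl bromide CC(C)=CCBr
Why: C-Alkylation of the ambident phloroglucinolate in water is the standard C-prenylation of acylphloroglucinols, the two free ring positions are equivalent, and one equivalent of bromide limits double prenylation.

Step 7
Reactants: 20 prenylated acylphloroglucinol; 21 Eschenmoser's salt (N,N-dimethylmethyleneiminium iodide); 18 dienone
Product: 24 target CNP0191741.1 (S at the quaternary carbon), via Mannich base 22 (not isolated), via ortho-quinone methide 23 (not isolated)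
Conditions: 20, 21 (1.05 equiv), CH2Cl2, rt; then 18 (1.0 equiv), toluene, 70 °C
Reagents that add atoms: Eschenmoser's salt C[N+](C)=C.[I-]
Why: A Mannich aminomethylation at the only free aromatic CH, thermal loss of the amine as its ammonium salt to the ortho-quinone methide and Michael addition of C6 of 18 (its only unsubstituted nucleophilic carbon) is the known way to unsymmetrical methylene-bridged acylphloroglucinol dimers, and it leaves C4 untouched (the descriptor changes from R to S only because the priorities of the ring branches change).

Compound list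
1 | 1-(2,4,6-triisopropylphenyl)ethanol (one enantiomer, drawn without its configuration here and in all its ethers) | CC(O)c1c(C(C)C)cc(C(C)C)cc1C(C)C | starting material
2 | trichloroethylene | ClC=C(Cl)Cl | starting material
3 | prenyl bromide | CC(C)=CCBr | starting material
4 | (E)-1,2-dichlorovinyl ether of 1 | CC(O/C(Cl)=C\Cl)c1c(C(C)C)cc(C(C)C)cc1C(C)C | intermediate
5 | chloroethynyl ether of 1 | CC(OC#CCl)c1c(C(C)C)cc(C(C)C)cc1C(C)C | intermediate
6 | lithium alkoxyacetylide of 1 | CC(OC#C[Li])c1c(C(C)C)cc(C(C)C)cc1C(C)C | intermediate
7 | 1-(2,4,6-triisopropylphenyl)ethyl 5-methylhex-4-en-1-ynyl ether | CC(OC#CCC=C(C)C)c1c(C(C)C)cc(C(C)C)cc1C(C)C | intermediate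
8 | ethylmagnesium bromide | CC[Mg]Br | starting material
9 | isobutyryl chloride | CC(C)C(=O)Cl | starting material
10 | alkenylcopper (ethyl and copper cis) | CC(O/C(CC)=C(\CC=C(C)C)[Cu])c1c(C(C)C)cc(C(C)C)cc1C(C)C | intermediate
11 | (E)-2-methyl-4-(3-methylbut-2-enyl)-5-[1-(2,4,6-triisopropylphenyl)ethoxy]hept-4-en-3-one | CC(O/C(CC)=C(\CC=C(C)C)C(=O)C(C)C)c1c(C(C)C)cc(C(C)C)cc1C(C)C | intermediate
12 | lithium dienolate of 11 | CC(OC(=CC)C(CC=C(C)C)=C(O[Li])C(C)C)c1c(C(C)C)cc(C(C)C)cc1C(C)C | intermediate
13 | 1-silyloxy-3-alkoxydiene (TMS dienol ether of 11) | CC(OC(=CC)C(CC=C(C)C)=C(O[Si](C)(C)C)C(C)C)c1c(C(C)C)cc(C(C)C)cc1C(C)C | intermediate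
14 | malonyl dichloride | O=C(Cl)CC(=O)Cl | starting material
15 | β-keto acid chloride (11 acylated at the former ethyl CH2, epimers at that carbon) | CC(O/C(C(C)C(=O)CC(=O)Cl)=C(\CC=C(C)C)C(=O)C(C)C)c1c(C(C)C)cc(C(C)C)cc1C(C)C | intermediate
16 | dienylketene | CC(O/C(C(C)=C(O)C=C=O)=C(\CC=C(C)C)C(=O)C(C)C)c1c(C(C)C)cc(C(C)C)cc1C(C)C | intermediate
17 | (4R)-5-hydroxy-2-methyl-4-(3-methylbut-2-enyl)-4-(2-methylpropanoyl)-3-[1-(2,4,6-triisopropylphenyl)ethoxy]cyclohexa-2,5-dien-1-one | CC(OC1=C(C)C(=O)C=C(O)[C@@]1(CC=C(C)C)C(=O)C(C)C)c2c(C(C)C)cc(C(C)C)cc2C(C)C | intermediate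
18 | (4R)-3,5-dihydroxy-2-methyl-4-(3-methylbut-2-enyl)-4-(2-methylpropanoyl)cyclohexa-2,5-dien-1-one | OC1=C(C)C(=O)C=C(O)[C@@]1(CC=C(C)C)C(=O)C(C)C | intermediate
19 | phlorisobutyrophenone | CC(C)C(=O)c1c(O)cc(O)cc1O | starting material
20 | 2-methyl-1-[2,4,6-trihydroxy-3-(3-methylbut-2-enyl)phenyl]propan-1-one | CC(C)=CCc1c(O)cc(O)c(C(=O)C(C)C)c1O | intermediate
21 | Eschenmoser's salt | C[N+](C)=C.[I-] | starting material
22 | Mannich base (dimethylaminomethyl derivative of 20) | CC(C)=CCc1c(O)c(CN(C)C)c(O)c(C(=O)C(C)C)c1O | intermediate
23 | ortho-quinone methide of 20 | C=C1C(=O)C(CC=C(C)C)=C(O)C(C(=O)C(C)C)=C1O | intermediate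
24 | CNP0191741.1 | CC(C)=CCc1c(O)c(CC2=C(O)[C@@](CC=C(C)C)(C(=O)C(C)C)C(O)=C(C)C2=O)c(O)c(C(=O)C(C)C)c1O | target

Total step count: 7. Longest linear sequence: 6 (steps 1, 2, 3, 4, 5, 7).

Steps most likely to fail

1. Step 4.
   - Risk: intermolecular double acylation and ketene dimerisation may outrun ring closure. Acid may strip the auxiliary before closure, which reopens lactonisation. Facial discrimination may be weak.
   - Fallback: known chemistry, with the two bonds made in separate operations. It sets out from 11 and comes back at 17.
   - Lithium dienolate 12 is acylated at its γ-carbon with tert-butyl 3-chloro-3-oxopropanoate to the isolable tert-butyl β-keto ester F1.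
   - Heating this ester in toluene expels tert-butanol, the established neutral entry to acylketenes. This delivers ketene 16 free of acid chloride, HCl and base, and 16 closes to 17.
   - The C4 epimers are separated as diastereomers, so the auxiliary serves as a resolving handle even if induction is weak.

2. Step 2.
   - Risk: carbocupration at the hindered oxygen-bearing carbon may be slow, and the alkenylcopper may lose alkoxide by β-elimination on warming.
   - Fallback: it sets out from 6 and comes back at 11.
   - The acetylide is acylated with N-methoxy-N-methylisobutyramide to the push–pull alkoxy ynone F2.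
   - Both substituents of this ynone polarise the triple bond in the same sense, so conjugate addition of ethylcopper (from 8 and CuBr·SMe2) at the oxygen-bearing carbon should be fast at −78 °C.
   - The α-cuprated enone is trapped with 3 to give 11. Its alkene geometry does not matter because step 3 erases it.

3. Step 7.
   - Risk: retro-Mannich scrambling may lead to symmetrical dimers, and liberated amine may deacylate (retro-Claisen) the dienone with aromatisation.
   - Fallback: it sets out from 20 and comes back at 24.
   - Vilsmeier–Haack formylation gives the 2,4,6-trihydroxy-3-(2-methylpropanoyl)-5-(3-methylbut-2-enyl)benzaldehyde F3.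
   - Proline-catalysed three-component reductive alkylation of 18 with this aldehyde and Hantzsch ester follows. The Knoevenagel adduct F4 is reduced as it forms, which gives 24 without any amine leaving group.

Further compounds
F1 | step 4 | tert-butyl β-keto ester (15 with O-tert-butyl in place of Cl) | CC(O/C(C(C)C(=O)CC(=O)OC(C)(C)C)=C(\CC=C(C)C)C(=O)C(C)C)c1c(C(C)C)cc(C(C)C)cc1C(C)C
F2 | step 2 | 4-methyl-1-[1-(2,4,6-triisopropylphenyl)ethoxy]pent-1-yn-3-one | CC(OC#CC(=O)C(C)C)c1c(C(C)C)cc(C(C)C)cc1C(C)C
F3 | step 7 | 2,4,6-trihydroxy-3-(2-methylpropanoyl)-5-(3-methylbut-2-enyl)benzaldehyde | CC(C)=CCc1c(O)c(C=O)c(O)c(C(=O)C(C)C)c1O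
F4 | step 7 | Knoevenagel adduct of F3 and 18 (arylmethylidene at C6) | CC(C)=CCc1c(O)c(C=C2C(=O)C(C)=C(O)[C@](CC=C(C)C)(C(=O)C(C)C)C2=O)c(O)c(C(=O)C(C)C)c1O
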